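**Retrosynthetic overview** (core numbered as cyclopenta[c]pyran: C1 lactone carbonyl, O2, C3, C4, C4a, C5, C6, C7, C7a)
1. Last bond: acid 35 opens spiro-epoxide 16 at its CH2 terminus, giving the primary ester and the C7 tertiary alcohol together.
2. The δ-lactone ring (C1, O2, C3, C4, C4a, C7a) is closed on a finished cyclopentene by stitching one CO2 between C7a and C3 (C1–C7a and O2–C3, step 7). This works because O2 sits on C3, an allylic CH2 next to the C4 methylidene, and C1 sits on C7a, the γ-end of the allyl unit C7a=C7–CH2 that later carries the C7 and CH2 oxygens.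
3. Cyclopentene 10 comes from (R)-4-silyloxycyclopentenone 1: C4a by conjugate addition–elimination, C6 by Luche reduction, C7a reset by kinetic protonation (step 8), C7 by hydroxyl-directed epoxidation.
4. Acid 35 comes from (R)-pulegone 17: Favorskii contraction, all-cis triad by hydrogenation of a tetrasubstituted enoate, seven-membered ring by ring-closing metathesis, diene by dehydration.
5. Ring order: core – cyclopentane (bought), δ-lactone (step 7), oxirane (step 10, opened in step 24); acid – cyclopentane (step 11), cycloheptene (step 21).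

Key step: step 7

Remarks on the chemistry: step 7 is expected to place the carboxyl group anti to the C4a side chain (trans-fused lactone 12); any cis epimer formed is compound 14 itself and passes through step 8 unchanged. Compound 19 forms as a cis/trans mixture (drawn trans), and 31–33 are mixtures at the two chain carbons that become sp2 in step 22. The SMILES strings are the authority for configuration.

**Steps 1–10: iridoid core**

Step 1
Reactants: 1 (R)-4-[(tert-butyldimethylsilyl)oxy]cyclopent-2-en-1-one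
Product: 3 (R)-4-(prop-1-en-2-yl)cyclopent-2-en-1-one, via silyloxy ketone adduct 2 (not isolated)
Conditions: CH2=C(CH3)MgBr (1.5 equiv), CuBr·SMe2 (10 mol %), THF, −78 °C; NH4Cl work-up; then DBU (1.1 equiv), CH2Cl2, 0 °C
Reagents that add atoms: isopropenylmagnesium bromide, C=C(C)[Mg]Br
Why: Copper-catalysed conjugate addition anti to the silyloxy group, then E1cB loss of silanol (conjugate addition–elimination), should transpose the enone and fix the isopropenyl-bearing carbon as (R).

Step 2
Reactants: 3 (R)-4-(prop-1-en-2-yl)cyclopent-2-en-1-one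
Product: 4 (R)-2-iodo-4-(prop-1-en-2-yl)cyclopent-2-en-1-one
Conditions: I2 (1.5 equiv), pyridine/CH2Cl2 (1:1), 0 °C to rt
Reagents that add atoms: iodine, II
Why: Johnson α-iodination of an enone (pyridine addition, iodination, elimination) should functionalise C2 only and leave the C4 stereocentre alone.

Step 3
Reactants: 4 (R)-2-iodo-4-(prop-1-en-2-yl)cyclopent-2-en-1-one
Product: 5 (1S,4R)-2-iodo-4-(prop-1-en-2-yl)cyclopent-2-en-1-ol
Conditions: NaBH4, CeCl3·7H2O, MeOH, −78 °C
Reagents that add atoms: none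
Why: Luche 1,2-reduction should deliver hydride to the face opposite the C4 isopropenyl group, so the new carbinol centre is cis to it.

Step 4
Reactants: 5 (1S,4R)-2-iodo-4-(prop-1-en-2-yl)cyclopent-2-en-1-ol
Product: 6 tert-butyl{[(1S,4R)-2-iodo-4-(prop-1-en-2-yl)cyclopent-2-en-1-yl]oxy}dimethylsilane
Conditions: TBSCl, imidazole, DMF, rt
Reagents that add atoms: tert-butyldimethylsilyl chloride, C[Si](C)(Cl)C(C)(C)C
Why: Standard silylation of a secondary allylic alcohol; no stereocentre is touched.

Step 5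
Reactants: 6 tert-butyl{[(1S,4R)-2-iodo-4-(prop-1-en-2-yl)cyclopent-2-en-1-yl]oxy}dimethylsilane
Product: 7 tert-butyl{[(1S,4R)-4-(3-chloroprop-1-en-2-yl)-2-iodocyclopent-2-en-1-yl]oxy}dimethylsilane
Conditions: Ca(OCl)2, solid CO2, CH2Cl2/H2O, 0 °C
Reagents that add atoms: calcium hypochlorite, [Ca+2].[O-]Cl.[O-]Cl
Why: Ene-type allylic chlorination by HOCl made in the flask should select the electron-rich 1,1-disubstituted alkene over the iodo-substituted ring alkene and give the 2-substituted allyl chloride without forming a stereocentre.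

Step 6
Reactants: 7 tert-butyl{[(1S,4R)-4-(3-chloroprop-1-en-2-yl)-2-iodocyclopent-2-en-1-yl]oxy}dimethylsilane
Product: 10 2-{[(3R,5S)-5-[(tert-butyldimethylsilyl)oxy]-3-(3-chloroprop-1-en-2-yl)cyclopent-1-en-1-yl]methyl}-4,4,5,5-tetramethyl-1,3,2-dioxaborolane, via alkenylmagnesium chloride 8 (not isolated), via iodomethyl boronate complex 9 (not isolated)
Conditions: i-PrMgCl·LiCl (1.1 equiv), THF, −40 °C; ICH2B(pin) (1.2 equiv), −78 °C to rt
Reagents that add atoms: 2-(iodomethyl)-4,4,5,5-tetramethyl-1,3,2-dioxaborolane, CC1(C)OB(CI)OC1(C)C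
Why: Iodine–magnesium exchange followed by Matteson homologation (boronate complex, 1,2-metallate shift with loss of iodide) should give the allylboronate, while the allylic chloride, which needs copper to couple with a Grignard reagent at low temperature, survives.

Step 7
Reactants: 10 2-{[(3R,5S)-5-[(tert-butyldimethylsilyl)oxy]-3-(3-chloroprop-1-en-2-yl)cyclopent-1-en-1-yl]methyl}-4,4,5,5-tetramethyl-1,3,2-dioxaborolane
Product: 12 (4aR,6S,7aS)-6-[(tert-butyldimethylsilyl)oxy]-4,7-dimethylidenehexahydrocyclopenta[c]pyran-1(3H)-one (trans-fused), via potassium carboxylate 11 (not isolated)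
Conditions: (IPr)CuCl (10 mol %; IPr = 1,3-bis(2,6-diisopropylphenyl)imidazol-2-ylidene), KOtBu (1.05 equiv), CO2 (1 atm), THF (0.01 M), 25 °C; then 18-crown-6 (0.2 equiv), 65 °C
Reagents that add atoms: carbon dioxide, O=C=O
Why: The allylboronate is transmetallated by (IPr)Cu–OtBu to an allylcopper, which adds to CO2 through a closed six-membered SE2′ transition state at the γ-carbon C7a; this forms C1–C7a, moves the alkene into the exocyclic C7 methylidene and gives potassium carboxylate 11 (closest known reaction: copper-catalysed γ-selective carboxylation of allylboronates with CO2). On warming, 11 displaces the primary allylic chloride at C3 in a 6-exo-tet SN2 closure (O2–C3), a plain carboxylate alkylation, so the δ-lactone is the only ring formed and both new bonds come from one CO2 molecule. The one new stereocentre, C7a, is under substrate control: copper and CO2 should approach the cyclopentene face anti to the C4a side chain and the C6 silyloxy group, which gives the trans ring fusion of 12; this is accepted because step 8 resets C7a. The step needs γ- over α-carboxylation, secured by the cyclic SE2′ transition state. It also needs carboxylation to outrun copper-mediated allyl–allyl coupling, secured by CO2 saturation, the low reactivity of an allylic chloride toward the hindered copper allyl, and high dilution.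

Step 8
Reactants: 12 (4aR,6S,7aS)-6-[(tert-butyldimethylsilyl)oxy]-4,7-dimethylidenehexahydrocyclopenta[c]pyran-1(3H)-one
Product: 14 (4aR,6S,7aR)-6-[(tert-butyldimethylsilyl)oxy]-4,7-dimethylidenehexahydrocyclopenta[c]pyran-1(3H)-one (cis-fused), via lithium dienolate 13 (not isolated)
Conditions: LiN(i-Pr)2 (1.1 equiv), THF, −78 °C; then AcOH (3 equiv), −78 °C
Reagents that add atoms: none
Why: Deprotonation at the doubly activated C7a gives an extended dienolate, and kinetic α-protonation from the convex face (the side of H-4a, opposite the silyloxy group) should give the cis ring fusion; this is deconjugative kinetic protonation of a dienolate.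

Step 9
Reactants: 14 (4aR,6S,7aR)-6-[(tert-butyldimethylsilyl)oxy]-4,7-dimethylidenehexahydrocyclopenta[c]pyran-1(3H)-one
Product: 15 (4aR,6S,7aR)-6-hydroxy-4,7-dimethylidenehexahydrocyclopenta[c]pyran-1(3H)-one
Conditions: HF·pyridine, THF/pyridine, 0 °C to rt
Reagents that add atoms: none
Why: Buffered fluoride cleavage of the silyl ether is non-basic, so the exocyclic alkene should not move into conjugation and no stereocentre is touched.

Step 10
Reactants: 15 (4aR,6S,7aR)-6-hydroxy-4,7-dimethylidenehexahydrocyclopenta[c]pyran-1(3H)-one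
Product: 16 (4aR,6S,7S,7aR)-6-hydroxy-4-methylidenehexahydro-1H-spiro[cyclopenta[c]pyran-7,2'-oxiran]-1-one (epoxide oxygen cis to the C6 hydroxyl)
Conditions: VO(acac)2 (5 mol %), t-BuOOH (1.5 equiv), CH2Cl2, 0 °C to rt
Reagents that add atoms: tert-butyl hydroperoxide, CC(C)(C)OO
Why: Vanadium-catalysed hydroxyl-directed epoxidation of the allylic alcohol should deliver oxygen to the C7 methylidene on the face of the C6 hydroxyl, setting C7, and leave the undirected C4 methylidene alone.

**Steps 11–23: acid 35**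

Step 11
Reactants: 17 (R)-pulegone
Product: 19 methyl (1S,5R)-5-methyl-2-(propan-2-ylidene)cyclopentane-1-carboxylate (methyl pulegenate), via pulegone dibromide 18 (not isolated)
Conditions: Br2, NaHCO3, Et2O, −10 °C; then NaOMe, MeOH, reflux
Reagents that add atoms: sodium methoxide, [Na+].[O-]C
Why: Bromination of the isopropylidene alkene, then Favorskii ring contraction with loss of HBr, gives the cyclopentanecarboxylate without involving the methyl-bearing stereocentre of pulegone.

Step 12
Reactants: 19 methyl (1S,5R)-5-methyl-2-(propan-2-ylidene)cyclopentane-1-carboxylate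
Product: 21 methyl (1S,5R)-5-methyl-2-oxocyclopentane-1-carboxylate, via ozonide 20 (not isolated)
Conditions: O3, CH2Cl2, −78 °C; then Me2S, −78 °C to rt
Reagents that add atoms: ozone, [O-][O+]=O
Why: Ozonolysis with reductive work-up cleaves the tetrasubstituted alkene to the β-keto ester, whose ester-bearing carbon equilibrates to the trans isomer.

Step 13
Reactants: 21 methyl (1S,5R)-5-methyl-2-oxocyclopentane-1-carboxylate
Product: 22 methyl (R)-5-methyl-2-{[(trifluoromethyl)sulfonyl]oxy}cyclopent-1-ene-1-carboxylate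
Conditions: Tf2O, i-Pr2NEt, CH2Cl2, −78 °C
Reagents that add atoms: trifluoromethanesulfonic anhydride, O=S(=O)(OS(=O)(=O)C(F)(F)F)C(F)(F)F
Why: Enol triflate formation from a β-keto ester removes the labile ester-bearing stereocentre and leaves the methyl-bearing one untouched.

Step 14
Reactants: 22 methyl (R)-5-methyl-2-{[(trifluoromethyl)sulfonyl]oxy}cyclopent-1-ene-1-carboxylate
Product: 23 methyl (R)-2-(2-tert-butoxy-2-oxoethyl)-5-methylcyclopent-1-ene-1-carboxylate
Conditions: BrZnCH2CO2t-Bu (1.5 equiv), Pd(PPh3)4 (5 mol %), THF, 60 °C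
Reagents that add atoms: (2-tert-butoxy-2-oxoethyl)zinc bromide, CC(C)(C)OC(=O)C[Zn]Br
Why: Negishi coupling of the electron-poor enol triflate with the Reformatsky zinc enolate installs the acetate arm without creating a stereocentre.

Step 15
Reactants: 23 methyl (R)-2-(2-tert-butoxy-2-oxoethyl)-5-methylcyclopent-1-ene-1-carboxylate
Product: 24 methyl (1R,2R,5R)-2-(2-tert-butoxy-2-oxoethyl)-5-methylcyclopentane-1-carboxylate (all-cis)
Conditions: H2 (50 bar), 10 % Pd on carbon, EtOAc, rt
Reagents that add atoms: none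
Why: Heterogeneous hydrogenation adds both hydrogens syn from the face opposite the C5 methyl group, so the two new centres should be cis to each other and to the methyl.

Step 16
Reactants: 24 methyl (1R,2R,5R)-2-(2-tert-butoxy-2-oxoethyl)-5-methylcyclopentane-1-carboxylate
Product: 25 tert-butyl 2-[(1R,2R,3R)-2-(hydroxymethyl)-3-methylcyclopentyl]acetate
Conditions: LiBH4, THF/MeOH, 0 °C to rt
Reagents that add atoms: none
Why: Lithium borohydride reduces the methyl ester and should spare the tert-butyl ester (chemoselective ester reduction); no stereocentre is touched.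

Step 17
Reactants: 25 tert-butyl 2-[(1R,2R,3R)-2-(hydroxymethyl)-3-methylcyclopentyl]acetate
Product: 26 tert-butyl 2-[(1R,2R,3R)-2-(iodomethyl)-3-methylcyclopentyl]acetate
Conditions: I2, PPh3, imidazole, CH2Cl2, 0 °C
Reagents that add atoms: iodine, II
Why: Appel-type iodination of a primary alcohol under neutral conditions; no stereocentre is touched.

Step 18
Reactants: 26 tert-butyl 2-[(1R,2R,3R)-2-(iodomethyl)-3-methylcyclopentyl]acetate
Product: 28 tert-butyl 2-[(1R,2R,3R)-3-methyl-2-(3-methyl-2-oxobutyl)cyclopentyl]acetate, via alkylzinc iodide 27 (not isolated)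
Conditions: Zn dust, LiCl, THF, 40 °C; then i-PrCOCl, Pd(PPh3)4 (5 mol %), THF, rt
Reagents that add atoms: isobutyryl chloride, CC(C)C(Cl)=O
Why: Zinc insertion into the primary iodide and palladium-catalysed Negishi acylation give the isopropyl ketone in the presence of the ester; no stereocentre is touched.

Step 19
Reactants: 28 tert-butyl 2-[(1R,2R,3R)-3-methyl-2-(3-methyl-2-oxobutyl)cyclopentyl]acetate
Product: 29 tert-butyl 2-[(1R,2R,3R)-3-methyl-2-(3-methyl-2-methylidenebutyl)cyclopentyl]acetate
Conditions: Ph3PCH3Br, KOtBu, THF, 0 to 50 °C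
Reagents that add atoms: methyltriphenylphosphonium bromide, C[P+](c1ccccc1)(c1ccccc1)c1ccccc1.[Br-]
Why: Wittig methylenation converts the ketone into the 1,1-disubstituted alkene needed for ring closure; the ring centres are not epimerisable.

Step 20
Reactants: 29 tert-butyl 2-[(1R,2R,3R)-3-methyl-2-(3-methyl-2-methylidenebutyl)cyclopentyl]acetate
Product: 31 tert-butyl 3-hydroxy-2-[(1S,2R,3R)-3-methyl-2-(3-methyl-2-methylidenebutyl)cyclopentyl]pent-4-enoate (mixture at the two chain centres), via lithium ester enolate 30 (not isolated)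
Conditions: LiN(i-Pr)2, THF, −78 °C; acrolein, −78 °C; NH4Cl
Reagents that add atoms: acrolein, C=CC=O
Why: Aldol 1,2-addition of the lithium ester enolate to acrolein adds the last two ring carbons; the two new centres form unselectively and both are removed in step 22.

Step 21
Reactants: 31 tert-butyl 3-hydroxy-2-[(1S,2R,3R)-3-methyl-2-(3-methyl-2-methylidenebutyl)cyclopentyl]pent-4-enoate
Product: 32 tert-butyl (1R,3aS,8aR)-5-hydroxy-1-methyl-7-(propan-2-yl)-1,2,3,3a,4,5,8,8a-octahydroazulene-4-carboxylate (mixture at C4 and C5)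
Conditions: second-generation Grubbs catalyst RuCl2(=CHPh)(H2IMes)(PCy3) (5 mol %), CH2Cl2 (0.005 M), 40 °C
Reagents that add atoms: none
Why: Ring-closing metathesis between the vinyl group and the 1,1-disubstituted alkene should close the seven-membered ring as the trisubstituted isopropyl alkene with loss of ethene.

Step 22
Reactants: 32 tert-butyl (1R,3aS,8aR)-5-hydroxy-1-methyl-7-(propan-2-yl)-1,2,3,3a,4,5,8,8a-octahydroazulene-4-carboxylate
Product: 34 tert-butyl (1R,3aS,8aR)-1-methyl-7-(propan-2-yl)-1,2,3,3a,8,8a-hexahydroazulene-4-carboxylate, via allylic mesylate 33 (not isolated)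
Conditions: MsCl, Et3N, CH2Cl2, 0 °C; then DBU, rt
Reagents that add atoms: none
Why: Mesylation and E1cB elimination of the β-mesyloxy ester place the new alkene between the ester carbon and the former carbinol carbon, giving the conjugated dienoate and erasing both unselective centres.

Step 23
Reactants: 34 tert-butyl (1R,3aS,8aR)-1-methyl-7-(propan-2-yl)-1,2,3,3a,8,8a-hexahydroazulene-4-carboxylate
Product: 35 (1R,3aS,8aR)-1-methyl-7-(propan-2-yl)-1,2,3,3a,8,8a-hexahydroazulene-4-carboxylic acid
Conditions: TFA/CH2Cl2 (1:4), 0 °C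
Reagents that add atoms: none
Why: Acidolysis of the tert-butyl ester frees the acid with loss of isobutene; no stereocentre is touched.

**Step 24: union**

Step 24
Reactants: 16 (4aR,6S,7S,7aR)-6-hydroxy-4-methylidenehexahydro-1H-spiro[cyclopenta[c]pyran-7,2'-oxiran]-1-one; 35 (1R,3aS,8aR)-1-methyl-7-(propan-2-yl)-1,2,3,3a,8,8a-hexahydroazulene-4-carboxylic acid
Product: 36 nardostachysin
Conditions: Ti(OiPr)4 (1.5 equiv), CH2Cl2, rt
Reagents that add atoms: none
Why: Titanium-mediated opening of a 2,3-epoxy alcohol by a carboxylic acid (Sharpless-type) should occur at the unsubstituted CH2 terminus, so the configuration at C7 set in step 10 is kept and the ester and tertiary alcohol appear together.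

**Compound list**
1 | (R)-4-[(tert-butyldimethylsilyl)oxy]cyclopent-2-en-1-one | O=C1C=C[C@H](O[Si](C)(C)C(C)(C)C)C1 | starting material
2 | (3S,4R)-4-[(tert-butyldimethylsilyl)oxy]-3-(prop-1-en-2-yl)cyclopentan-1-one | CC(=C)[C@@H]1CC(=O)C[C@H]1O[Si](C)(C)C(C)(C)C | intermediate
3 | (R)-4-(prop-1-en-2-yl)cyclopent-2-en-1-one | CC(=C)[C@H]1C=CC(=O)C1 | intermediate
4 | (R)-2-iodo-4-(prop-1-en-2-yl)cyclopent-2-en-1-one | CC(=C)[C@H]1C=C(I)C(=O)C1 | intermediate
5 | (1S,4R)-2-iodo-4-(prop-1-en-2-yl)cyclopent-2-en-1-ol | CC(=C)[C@H]1C=C(I)[C@@H](O)C1 | intermediate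
6 | tert-butyl{[(1S,4R)-2-iodo-4-(prop-1-en-2-yl)cyclopent-2-en-1-yl]oxy}dimethylsilane | CC(=C)[C@H]1C=C(I)[C@@H](O[Si](C)(C)C(C)(C)C)C1 | intermediate
7 | tert-butyl{[(1S,4R)-4-(3-chloroprop-1-en-2-yl)-2-iodocyclopent-2-en-1-yl]oxy}dimethylsilane | ClCC(=C)[C@H]1C=C(I)[C@@H](O[Si](C)(C)C(C)(C)C)C1 | intermediate
8 | alkenylmagnesium chloride derived from 7 | ClCC(=C)[C@H]1C=C([Mg]Cl)[C@@H](O[Si](C)(C)C(C)(C)C)C1 | intermediate
9 | chloromagnesium (iodomethyl)(alkenyl)pinacolatoborate complex | ClCC(=C)[C@H]1C=C([B-]2(CI)OC(C)(C)C(C)(C)O2)[C@@H](O[Si](C)(C)C(C)(C)C)C1.[Mg+]Cl | intermediate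
10 | 2-{[(3R,5S)-5-[(tert-butyldimethylsilyl)oxy]-3-(3-chloroprop-1-en-2-yl)cyclopent-1-en-1-yl]methyl}-4,4,5,5-tetramethyl-1,3,2-dioxaborolane | ClCC(=C)[C@H]1C=C(CB2OC(C)(C)C(C)(C)O2)[C@@H](O[Si](C)(C)C(C)(C)C)C1 | intermediate
11 | potassium 4-[(tert-butyldimethylsilyl)oxy]-2-(3-chloroprop-1-en-2-yl)-5-methylidenecyclopentane-1-carboxylate (carboxylate trans to the side chain, silyloxy cis to it) | ClCC(=C)[C@@H]1C[C@H](O[Si](C)(C)C(C)(C)C)C(=C)[C@H]1C(=O)[O-].[K+] | intermediate
12 | (4aR,6S,7aS)-6-[(tert-butyldimethylsilyl)oxy]-4,7-dimethylidenehexahydrocyclopenta[c]pyran-1(3H)-one (trans-fused) | C=C1COC(=O)[C@H]2[C@H]1C[C@H](O[Si](C)(C)C(C)(C)C)C2=C | intermediate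
13 | lithium dienolate of 12 | C=C1COC([O-])=C2[C@H]1C[C@H](O[Si](C)(C)C(C)(C)C)C2=C.[Li+] | intermediate
14 | (4aR,6S,7aR)-6-[(tert-butyldimethylsilyl)oxy]-4,7-dimethylidenehexahydrocyclopenta[c]pyran-1(3H)-one (cis-fused) | C=C1COC(=O)[C@@H]2[C@H]1C[C@H](O[Si](C)(C)C(C)(C)C)C2=C | intermediate
15 | (4aR,6S,7aR)-6-hydroxy-4,7-dimethylidenehexahydrocyclopenta[c]pyran-1(3H)-one | C=C1COC(=O)[C@@H]2[C@H]1C[C@H](O)C2=C | intermediate
16 | (4aR,6S,7S,7aR)-6-hydroxy-4-methylidenehexahydro-1H-spiro[cyclopenta[c]pyran-7,2'-oxiran]-1-one | C=C1COC(=O)[C@@H]2[C@H]1C[C@H](O)[C@@]23CO3 | intermediate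
17 | (R)-pulegone | C[C@@H]1CCC(=C(C)C)C(=O)C1 | starting material
18 | pulegone dibromide, (5R)-2-bromo-2-(2-bromopropan-2-yl)-5-methylcyclohexan-1-one | C[C@@H]1CCC(Br)(C(C)(C)Br)C(=O)C1 | intermediate
19 | methyl (1S,5R)-5-methyl-2-(propan-2-ylidene)cyclopentane-1-carboxylate | COC(=O)[C@H]1[C@H](C)CCC1=C(C)C | intermediate
20 | secondary ozonide of 19 (spiro 1,2,4-trioxolane) | COC(=O)[C@H]1[C@H](C)CCC12OOC(C)(C)O2 | intermediate
21 | methyl (1S,5R)-5-methyl-2-oxocyclopentane-1-carboxylate | COC(=O)[C@H]1[C@H](C)CCC1=O | intermediate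
22 | methyl (R)-5-methyl-2-{[(trifluoromethyl)sulfonyl]oxy}cyclopent-1-ene-1-carboxylate | COC(=O)C1=C(OS(=O)(=O)C(F)(F)F)CC[C@H]1C | intermediate
23 | methyl (R)-2-(2-tert-butoxy-2-oxoethyl)-5-methylcyclopent-1-ene-1-carboxylate | COC(=O)C1=C(CC(=O)OC(C)(C)C)CC[C@H]1C | intermediate
24 | methyl (1R,2R,5R)-2-(2-tert-butoxy-2-oxoethyl)-5-methylcyclopentane-1-carboxylate | COC(=O)[C@H]1[C@@H](CC(=O)OC(C)(C)C)CC[C@H]1C | intermediate
25 | tert-butyl 2-[(1R,2R,3R)-2-(hydroxymethyl)-3-methylcyclopentyl]acetate | OC[C@H]1[C@@H](CC(=O)OC(C)(C)C)CC[C@H]1C | intermediate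
26 | tert-butyl 2-[(1R,2R,3R)-2-(iodomethyl)-3-methylcyclopentyl]acetate | IC[C@H]1[C@@H](CC(=O)OC(C)(C)C)CC[C@H]1C | intermediate
27 | alkylzinc iodide derived from 26 | I[Zn]C[C@H]1[C@@H](CC(=O)OC(C)(C)C)CC[C@H]1C | intermediate
28 | tert-butyl 2-[(1R,2R,3R)-3-methyl-2-(3-methyl-2-oxobutyl)cyclopentyl]acetate | CC(C)C(=O)C[C@H]1[C@@H](CC(=O)OC(C)(C)C)CC[C@H]1C | intermediate
29 | tert-butyl 2-[(1R,2R,3R)-3-methyl-2-(3-methyl-2-methylidenebutyl)cyclopentyl]acetate | CC(C)C(=C)C[C@H]1[C@@H](CC(=O)OC(C)(C)C)CC[C@H]1C | intermediate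
30 | lithium enolate of 29 | CC(C)C(=C)C[C@H]1[C@@H](C=C([O-])OC(C)(C)C)CC[C@H]1C.[Li+] | intermediate
31 | tert-butyl 3-hydroxy-2-[(1S,2R,3R)-3-methyl-2-(3-methyl-2-methylidenebutyl)cyclopentyl]pent-4-enoate | CC(C)C(=C)C[C@H]1[C@@H](C(C(O)C=C)C(=O)OC(C)(C)C)CC[C@H]1C | intermediate
32 | tert-butyl (1R,3aS,8aR)-5-hydroxy-1-methyl-7-(propan-2-yl)-1,2,3,3a,4,5,8,8a-octahydroazulene-4-carboxylate | CC(C)C1=CC(O)C(C(=O)OC(C)(C)C)[C@H]2CC[C@@H](C)[C@H]2C1 | intermediate
33 | methanesulfonate of 32 | CC(C)C1=CC(OS(C)(=O)=O)C(C(=O)OC(C)(C)C)[C@H]2CC[C@@H](C)[C@H]2C1 | intermediate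
34 | tert-butyl (1R,3aS,8aR)-1-methyl-7-(propan-2-yl)-1,2,3,3a,8,8a-hexahydroazulene-4-carboxylate | CC(C)C1=CC=C(C(=O)OC(C)(C)C)[C@H]2CC[C@@H](C)[C@H]2C1 | intermediate
35 | (1R,3aS,8aR)-1-methyl-7-(propan-2-yl)-1,2,3,3a,8,8a-hexahydroazulene-4-carboxylic acid | CC(C)C1=CC=C(C(=O)O)[C@H]2CC[C@@H](C)[C@H]2C1 | intermediate
36 | nardostachysin, [(4aR,6S,7S,7aR)-6,7-dihydroxy-4-methylidene-1-oxooctahydrocyclopenta[c]pyran-7-yl]methyl (1R,3aS,8aR)-1-methyl-7-(propan-2-yl)-1,2,3,3a,8,8a-hexahydroazulene-4-carboxylate | C=C1COC(=O)[C@@H]2[C@H]1C[C@H](O)[C@@]2(O)COC(=O)C1=CC=C(C(C)C)C[C@@H]2[C@H](C)CC[C@H]12 | target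

**Totals**
Total step count: 24. Longest linear sequence: 14 steps (steps 11–24, from 17); the core branch is 11 steps (steps 1–10 and 24).

**Steps most likely to fail**

Step 7. The allylcopper intermediate may couple with the pendant allylic chloride (carbon–carbon bond formation to a six-membered carbocycle) before it meets CO2, or the trans-disposed carboxylate may close slowly and oligomerise. The fallback separates the two bond formations and closes the ring by acyl activation. It sets out from 10: chloride is exchanged with CsOAc in DMF to give the allylic acetate F1. F1 is carboxylated under the same copper catalysis, now with no electrophile in the molecule, and the acetate is cleaved during a K2CO3/MeOH work-up to give the hydroxy acid F2. Yamaguchi lactonisation of F2 (2,4,6-trichlorobenzoyl chloride, Et3N, then DMAP, toluene, high dilution) comes back to the route at 12.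

Step 8. The dienolate may be protonated at the terminal methylidene carbon, which moves the alkene into conjugation, or from the wrong face. The fallback sets out from 12: DBU in CH2Cl2 drives the alkene fully into conjugation to give the single conjugated lactone F3. Photodeconjugation of F3 (254 nm, CH2Cl2, catalytic imidazole) forms a photodienol by 1,5-hydrogen shift from the C7 methyl group, and its ketonisation by protonation at C7a from the convex face comes back to the route at 14.

Step 24. The carboxylate may attack the tertiary epoxide carbon, or the lactone may exchange with isopropoxide, or the hindered dienoic acid may react too slowly. The fallback sets out from 15: hydroxyl-directed syn-dihydroxylation of the C7 methylidene with OsO4·TMEDA (CH2Cl2, −78 °C, NaHSO3 work-up) gives the triol F4. Selective Yamaguchi esterification of its primary hydroxyl with 35 comes back to the route at 36.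

**Further compounds**
F1 | step 7 | 2-[(1R,4S)-4-[(tert-butyldimethylsilyl)oxy]-3-[(4,4,5,5-tetramethyl-1,3,2-dioxaborolan-2-yl)methyl]cyclopent-2-en-1-yl]prop-2-en-1-yl acetate | CC(=O)OCC(=C)[C@H]1C=C(CB2OC(C)(C)C(C)(C)O2)[C@@H](O[Si](C)(C)C(C)(C)C)C1
F2 | step 7 | 4-[(tert-butyldimethylsilyl)oxy]-2-(3-hydroxyprop-1-en-2-yl)-5-methylidenecyclopentane-1-carboxylic acid (carboxyl trans to the side chain, silyloxy cis to it) | OCC(=C)[C@@H]1C[C@H](O[Si](C)(C)C(C)(C)C)C(=C)[C@H]1C(=O)O
F3 | step 8 | (4aS,6S)-6-[(tert-butyldimethylsilyl)oxy]-7-methyl-4-methylidene-4,4a,5,6-tetrahydrocyclopenta[c]pyran-1(3H)-one | C=C1COC(=O)C2=C(C)[C@@H](O[Si](C)(C)C(C)(C)C)C[C@@H]12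
F4 | step 24 | (4aR,6S,7S,7aR)-6,7-dihydroxy-7-(hydroxymethyl)-4-methylidenehexahydrocyclopenta[c]pyran-1(3H)-one | C=C1COC(=O)[C@@H]2[C@H]1C[C@H](O)[C@@]2(O)CO
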